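**Retrosynthetic overview**
The strategy rests on C1 of the ten-membered carbocycle (C1–C10): C1 is the oxirane CH, bonded to the quaternary oxirane carbon C10 and to C2 of the C2=C3 alkene. C2=C3 is therefore carried as an alkyne and C1 as an aldehyde, and C1–C2 is formed by intramolecular chromium/nickel alkynylation of an iodoalkyne.
The cyclisation precursor is cut at C8–C9 (sulfonyl carbanion carrying C9, C10 and C1, from (S)-2-methylglycidol) and at C6–C7 (Evans aldol of a succinate imide with the (Z)-enynal, which also closes the γ-lactone). C8 is set by oxazaborolidine reduction of a ketone.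
Ring order: γ-lactone (step 4), ten-membered carbocycle (step 18), oxirane by attack of the C10 oxygen on C1 with inversion (step 20).
The endgame is Z-selective semi-hydrogenation, α-methylenation of the lactone and esterification at C8 with the epoxy acid made from tiglic acid.

Key step: step 18

Remark: the germacrane numbering C1–C15 of the target is used for all intermediates. Lithium, boron and samarium enolates, alkoxides and carbanions formed by deprotonation or reduction are treated as activated forms of a numbered compound and carry no number of their own.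

**Route**

Step 1
Reactants: 1 (Z)-3-methylpent-2-en-4-yn-1-ol
Product: 3 (Z)-3-methyl-5-(trimethylsilyl)pent-2-en-4-yn-1-ol, via bis-silyl compound 2 (not isolated)
Conditions: n-BuLi (2.1 equiv), THF, −78 to 0 °C; Me3SiCl (2.2 equiv); then 1 M HCl, THF, 0 °C
Reagents that add atoms: chlorotrimethylsilane, C[Si](C)(C)Cl
Why: Double deprotonation (O–H and alkyne C–H), silylation of both anions and mild acid hydrolysis of the labile O–Si bond only (acetylide C-silylation) mask the acidic alkyne hydrogen for the later carbanion step without touching the Z alkene.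

Step 2
Reactants: 3 (Z)-3-methyl-5-(trimethylsilyl)pent-2-en-4-yn-1-ol
Product: 4 (Z)-3-methyl-5-(trimethylsilyl)pent-2-en-4-ynal
Conditions: MnO2 (activated, excess), CH2Cl2, rt, dark; used at once
Reagents that add atoms: none
Why: Heterogeneous MnO2 oxidation of an allylic alcohol under neutral conditions should keep the Z geometry of the enal.

Step 3
Reactants: 5 (S)-4-benzyl-2-oxazolidinone; 6 methyl 4-chloro-4-oxobutanoate
Product: 7 methyl 4-[(S)-4-benzyl-2-oxo-oxazolidin-3-yl]-4-oxobutanoate
Conditions: n-BuLi, THF, −78 °C; then 6, −78 to 0 °C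
Reagents that add atoms: none
Why: N-Acylation of the lithiated oxazolidinone by the acid chloride, which is far more reactive than the methyl ester.

Step 4
Reactants: 7 methyl 4-[(S)-4-benzyl-2-oxo-oxazolidin-3-yl]-4-oxobutanoate; 4 (Z)-3-methyl-5-(trimethylsilyl)pent-2-en-4-ynal
Product: 9 trans-lactone imide (C7 acyl-oxazolidinone γ-lactone bearing the silyl enyne at C6), via syn-aldol hydroxy ester 8 (not isolated)
Conditions: Bu2BOTf, i-Pr2NEt, CH2Cl2, −78 to 0 °C; 4, −78 to 0 °C; H2O2, MeOH, pH 7 buffer, 0 °C; then PPTS (cat.), CH2Cl2, rt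
Reagents that add atoms: none
Why: Evans boron aldol: the Z-boron enolate of the imide (soft enolisation at the imide α-CH2, not at the ester) reacts through a Zimmerman–Traxler chair on the face opposite the benzyl group to give the syn adduct with C6 and C7 as in the target, and the γ-hydroxy ester then closes to the lactone, a syn aldol giving the trans-4,5-disubstituted ring.

Step 5
Reactants: 9 trans-lactone imide
Product: 10 trans-lactone alcohol (C8 as CH2OH)
Conditions: NaBH4, THF/H2O (4:1), 0 °C to rt
Reagents that add atoms: none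
Why: Reductive removal of the Evans auxiliary: hydride attacks the activated exocyclic imide carbonyl, to which the lactone is much less reactive under these conditions, and C7 is not touched.

Step 6
Reactants: 10 trans-lactone alcohol
Product: 11 trans-lactone aldehyde (C8 as CHO)
Conditions: Dess–Martin periodinane, NaHCO3, CH2Cl2, 0 °C to rt; used crude
Reagents that add atoms: none
Why: Dess–Martin oxidation under buffered, non-basic conditions, so that the C7 centre α to the new aldehyde is not epimerised and the β-acyloxy group is not eliminated.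

Step 7
Reactants: 12 (S)-2-methylglycidol
Product: 13 4-methoxybenzyl ether of (S)-2-methylglycidol (stereocentre untouched)
Conditions: NaH, 4-methoxybenzyl chloride, Bu4NI (cat.), THF/DMF, 0 °C to rt
Reagents that add atoms: 4-methoxybenzyl chloride, COc1ccc(CCl)cc1
Why: Williamson etherification of the primary alkoxide; the only possible Payne rearrangement of this alkoxide is degenerate and stereoretentive, so C10 keeps its configuration.

Step 8
Reactants: 13 4-methoxybenzyl ether of (S)-2-methylglycidol
Product: 14 β-hydroxy sulfone PhSO2–C9H2–C10(CH3)(OH)–C1H2OPMB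
Conditions: PhSO2Na, DMF/H2O, 80 °C
Reagents that add atoms: sodium benzenesulfinate, [Na+].[O-]S(=O)c1ccccc1
Why: SN2 opening of the 2,2-disubstituted oxirane at its CH2 terminus by the sulfur of the sulfinate (epoxide opening to a β-hydroxy sulfone); the C10–O bond is not broken.

Step 9
Reactants: 14 β-hydroxy sulfone
Product: 15 β-(triethylsilyloxy) sulfone
Conditions: Et3SiOTf, 2,6-lutidine, CH2Cl2, −78 to 0 °C
Reagents that add atoms: triethylsilyl triflate, CC[Si](CC)(CC)OS(=O)(=O)C(F)(F)F
Why: Silyl triflate silylation of the hindered tertiary alcohol; the triethylsilyl group is chosen because it can later be removed beside a secondary TBS ether.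

Step 10
Reactants: 15 β-(triethylsilyloxy) sulfone; 11 trans-lactone aldehyde
Product: 16 β-hydroxy sulfone adduct (mixture at C8 and C9)
Conditions: 15 (1.3 equiv), n-BuLi, THF, −78 °C; then 11, −78 °C; AcOH quench at −78 °C
Reagents that add atoms: none
Why: Addition of the α-sulfonyl carbanion to the aldehyde (first stage of a Julia-type coupling) forms C8–C9, the aldehyde reacting much faster than the lactone at −78 °C; the new C8 and C9 centres need no control because both are erased in steps 11 and 12.

Step 11
Reactants: 16 β-hydroxy sulfone adduct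
Product: 17 β-keto sulfone (mixture at C9)
Conditions: Dess–Martin periodinane, CH2Cl2, 0 °C to rt
Reagents that add atoms: none
Why: Dess–Martin oxidation of the secondary alcohol gives the β-keto sulfone, which activates the C9–S bond for reductive cleavage.

Step 12
Reactants: 17 β-keto sulfone
Product: 18 C8 ketone
Conditions: SmI2 (2.5 equiv), THF/MeOH, −78 °C
Reagents that add atoms: none
Why: Reductive desulfonylation of an α-sulfonyl ketone by two single-electron transfers from SmI2; the samarium enolate should be protonated by MeOH at −78 °C before the β-silyloxy group can be lost, and lactone, alkyne and PMB ether are inert.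

Step 13
Reactants: 18 C8 ketone
Product: 19 (8R) alcohol
Conditions: (S)-2-methyl-CBS-oxazaborolidine (1 equiv), catecholborane, toluene, −78 to −40 °C
Reagents that add atoms: none
Why: Corey–Bakshi–Shibata reduction: with the α-branched C7 ring carbon as the large group, hydride should go to the face that gives the (8R) carbinol (same priority pattern as (R)-1-phenylethanol from acetophenone), and the Felkin–Anh preference of the C7 centre (hydride anti to the C6 branch) points the same way.

Step 14
Reactants: 19 (8R) alcohol
Product: 20 C8 TBS ether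
Conditions: t-BuMe2SiOTf, 2,6-lutidine, CH2Cl2, −78 to 0 °C
Reagents that add atoms: tert-butyldimethylsilyl triflate, CC(C)(C)[Si](C)(C)OS(=O)(=O)C(F)(F)F
Why: Silyl triflate silylation of the hindered secondary alcohol; it fixes the C8 oxygen so that it cannot translactonise later.

Step 15
Reactants: 20 C8 TBS ether
Product: 21 iodoalkyne
Conditions: N-iodosuccinimide, AgNO3 (0.3 equiv), acetone, rt, dark
Reagents that add atoms: N-iodosuccinimide, O=C1CCC(=O)N1I
Why: Silver-catalysed iododesilylation of the alkynylsilane (via the silver acetylide) gives the iodoalkyne without touching the silyl ethers on oxygen.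

Step 16
Reactants: 21 iodoalkyne
Product: 22 C1 primary alcohol
Conditions: DDQ, CH2Cl2/pH 7 buffer, 0 °C
Reagents that add atoms: none
Why: Oxidative cleavage of the PMB ether by DDQ under buffered conditions; silyl ethers, lactone and iodoalkyne are not oxidised.

Step 17
Reactants: 22 C1 primary alcohol
Product: 23 iodoenyne lactone aldehyde (cyclisation precursor)
Conditions: Dess–Martin periodinane, NaHCO3, CH2Cl2, 0 °C to rt
Reagents that add atoms: none
Why: Dess–Martin oxidation of the primary alcohol; the aldehyde has no α-hydrogen (quaternary C10) and is therefore configurationally safe.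

Step 18
Reactants: 23 iodoenyne lactone aldehyde
Product: 25 ten-membered cyclic enyne carbinol (1S), via alkynylchromium species 24 (not isolated)
Conditions: CrCl2 (8 equiv), NiCl2 (0.05 equiv), degassed THF, rt, 0.002 M, slow addition of 23
Reagents that add atoms: none
Why: Nozaki–Hiyama–Kishi alkynylation: NiCl2 is reduced by CrCl2 to zerovalent nickel, which inserts into the C2–I bond, and transmetalation to trivalent chromium gives alkynylchromium 24, which adds to the C1 aldehyde. The closest known reaction type is the intramolecular chromium/nickel coupling of iodoalkynes with aldehydes used to close ten-membered cyclic enynes and enediynes. The ten-membered carbocycle closes in a 10-exo-trig carbonyl addition that forms C1–C2, the linear alkyne and the Z-C4=C5 alkene bringing the two ends together with little transannular strain. The new C1 stereocentre is controlled by C10 in a non-chelated Felkin–Anh transition state: the C10–OSiEt3 bond lies anti to the incoming alkynyl group, which passes the C10 methyl group while the ring chain (C9) stays gauche, and this should give the (1S) carbinol with its oxygen anti to the C10 oxygen. The step needs chemoselectivity (the organochromium adds to the aldehyde, not to the lactone), ring closure over oligomerisation (high dilution, slow addition) and this facial selectivity, which the bulky, poorly coordinating triethylsilyl ether secures by suppressing chelation.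

Step 19
Reactants: 25 ten-membered cyclic enyne carbinol
Product: 26 C1,C10 diol
Conditions: PPTS, MeOH/CH2Cl2 (1:1), 0 °C to rt
Reagents that add atoms: none
Why: Acid-catalysed methanolysis removes the triethylsilyl ether, which is far more acid-labile than the secondary TBS ether even at a tertiary centre (selective silyl ether cleavage).

Step 20
Reactants: 26 C1,C10 diol
Product: 28 cyclic enyne oxirane (1R,10R), via mesylate 27 (not isolated)
Conditions: MeSO2Cl, Et3N, CH2Cl2, −20 °C; then DBU, 0 °C to rt
Reagents that add atoms: none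
Why: The secondary propargylic hydroxyl is mesylated selectively (the tertiary one is inert) and the C10 alkoxide then displaces the mesylate in an intramolecular SN2 reaction (3-exo-tet) with inversion at C1, which turns the (1S) carbinol into the (1R,10R) oxirane.

Step 21
Reactants: 28 cyclic enyne oxirane
Product: 29 (2Z,4Z)-diene oxirane
Conditions: H2 (1 atm), Pd/CaCO3 poisoned with Pb(OAc)2, quinoline, EtOAc, rt, monitored closely
Reagents that add atoms: none
Why: Syn addition of hydrogen on the poisoned palladium surface should stop at the alkene and give the Z-C2=C3 bond (Lindlar-type semi-hydrogenation of an alkynyl oxirane), the trisubstituted C4=C5 alkene and the oxirane being left intact.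

Step 22
Reactants: 29 (2Z,4Z)-diene oxirane
Product: 32 α-methylene lactone TBS ether, via Mannich base 30 (not isolated), via ammonium iodide 31 (not isolated)
Conditions: LiN(SiMe3)2, THF, −78 °C; Me2N=CH2+ I−, −78 °C to rt; MeI, MeOH, rt; NaHCO3 (aq), EtOAc, rt
Reagents that add atoms: Eschenmoser's salt, C[N+](C)=C.[I-]
Why: The lactone lithium enolate is aminomethylated by Eschenmoser's salt (Mannich reaction), the amine is quaternised and the ammonium salt eliminates (E1cB) to the exocyclic methylene; the transient C11 stereocentre disappears and C7 is untouched.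

Step 23
Reactants: 32 α-methylene lactone TBS ether
Product: 33 C8 alcohol
Conditions: Bu4NF, AcOH (1:1), THF, 0 °C to rt
Reagents that add atoms: none
Why: Fluoride cleavage of the TBS ether buffered with acetic acid, so that neither the vinyl oxirane nor the α-methylene lactone meets strong base or acid.

Step 24
Reactants: 34 tiglic acid
Product: 35 (E)-2-methylbut-2-en-1-ol
Conditions: LiAlH4, Et2O, 0 °C
Reagents that add atoms: none
Why: LiAlH4 reduces the conjugated acid by 1,2-addition to the allylic alcohol with the E geometry unchanged.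

Step 25
Reactants: 35 (E)-2-methylbut-2-en-1-ol
Product: 36 (2R,3R)-2,3-epoxy-2-methylbutan-1-ol
Conditions: Ti(OiPr)4, D-(−)-diethyl tartrate, t-BuOOH, 4 Å sieves, CH2Cl2, −20 °C
Reagents that add atoms: tert-butyl hydroperoxide, CC(C)(C)OO
Why: Sharpless asymmetric epoxidation: with the D-(−) tartrate the oxygen should be delivered to the face that gives the (2R,3R) epoxy alcohol (the mirror image of the (2S,3S) products formed from E-allylic alcohols with the L-(+) ester), and the E geometry fixes the cis relation of the two methyl groups.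

Step 26
Reactants: 36 (2R,3R)-2,3-epoxy-2-methylbutan-1-ol
Product: 37 (2S,3R)-2,3-dimethyloxirane-2-carboxylic acid
Conditions: TEMPO (cat.), PhI(OAc)2, MeCN/H2O, rt
Reagents that add atoms: water, O
Why: Oxoammonium oxidation takes the primary alcohol through the aldehyde hydrate to the acid without opening the oxirane; the descriptors change to (2S,3R) by priority only, with no change in space.

Step 27
Reactants: 37 (2S,3R)-2,3-dimethyloxirane-2-carboxylic acid; 33 C8 alcohol
Product: 39 target CNP0122107.1, via mixed anhydride 38 (not isolated)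
Conditions: 37, 2,4,6-trichlorobenzoyl chloride, Et3N, THF, rt; then 33, DMAP, toluene, rt
Reagents that add atoms: none
Why: Yamaguchi esterification: the mixed anhydride acylates the C8 hydroxyl under DMAP catalysis with retention at C8 and at both oxirane carbons of the acid, which has no α-hydrogen to epimerise.

**Compound list**
1 | (Z)-3-methylpent-2-en-4-yn-1-ol | C#C/C(C)=C\CO | starting material
2 | O,C-bis(trimethylsilyl) derivative of 1 | C[Si](C)(C)C#C/C(C)=C\CO[Si](C)(C)C | intermediate
3 | (Z)-3-methyl-5-(trimethylsilyl)pent-2-en-4-yn-1-ol | C[Si](C)(C)C#C/C(C)=C\CO | intermediate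
4 | (Z)-3-methyl-5-(trimethylsilyl)pent-2-en-4-ynal | C[Si](C)(C)C#C/C(C)=C\C=O | intermediate
5 | (S)-4-benzyl-2-oxazolidinone | O=C1N[C@@H](Cc2ccccc2)CO1 | starting material
6 | methyl 4-chloro-4-oxobutanoate | COC(=O)CCC(Cl)=O | starting material
7 | methyl 4-[(S)-4-benzyl-2-oxo-oxazolidin-3-yl]-4-oxobutanoate | COC(=O)CCC(=O)N1[C@@H](Cc2ccccc2)COC1=O | intermediate
8 | syn-aldol hydroxy ester (C6 OH, C7 imide, open chain) | COC(=O)C[C@H](C(=O)N1[C@@H](Cc2ccccc2)COC1=O)[C@H](O)/C=C(C)\C#C[Si](C)(C)C | intermediate
9 | trans-γ-lactone imide, C6 and C7 as in the target | O=C(N1[C@@H](Cc2ccccc2)COC1=O)[C@H]1CC(=O)O[C@@H]1/C=C(C)\C#C[Si](C)(C)C | intermediate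
10 | trans-γ-lactone with CH2OH (C8) at C7 and the (Z)-silyl enyne at C6 | OC[C@H]1CC(=O)O[C@@H]1/C=C(C)\C#C[Si](C)(C)C | intermediate
11 | trans-γ-lactone aldehyde (C8 CHO) | O=C[C@H]1CC(=O)O[C@@H]1/C=C(C)\C#C[Si](C)(C)C | intermediate
12 | (S)-2-methylglycidol | C[C@]1(CO)CO1 | starting material
13 | 2-[(4-methoxybenzyloxy)methyl]-2-methyloxirane from 12, stereocentre unchanged | C[C@]1(COCc2ccc(OC)cc2)CO1 | intermediate
14 | 1-(4-methoxybenzyloxy)-2-methyl-3-(phenylsulfonyl)propan-2-ol, C10 as in the target | C[C@](O)(COCc1ccc(OC)cc1)CS(=O)(=O)c1ccccc1 | intermediate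
15 | triethylsilyl ether of 14 | C[C@](O[Si](CC)(CC)CC)(COCc1ccc(OC)cc1)CS(=O)(=O)c1ccccc1 | intermediate
16 | β-hydroxy sulfone adduct, C8 OH and C9 SO2Ph, mixture at C8 and C9 | COc1ccc(COC[C@](C)(O[Si](CC)(CC)CC)C(C(O)[C@H]2CC(=O)O[C@@H]2/C=C(C)\C#C[Si](C)(C)C)S(=O)(=O)c2ccccc2)cc1 | intermediate
17 | β-keto sulfone, C8 ketone, mixture at C9 | COc1ccc(COC[C@](C)(O[Si](CC)(CC)CC)C(C(=O)[C@H]2CC(=O)O[C@@H]2/C=C(C)\C#C[Si](C)(C)C)S(=O)(=O)c2ccccc2)cc1 | intermediate
18 | C8 ketone with C10 OSiEt3 and C1 OPMB | COc1ccc(COC[C@](C)(O[Si](CC)(CC)CC)CC(=O)[C@H]2CC(=O)O[C@@H]2/C=C(C)\C#C[Si](C)(C)C)cc1 | intermediate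
19 | (8R) alcohol | COc1ccc(COC[C@](C)(O[Si](CC)(CC)CC)C[C@@H](O)[C@H]2CC(=O)O[C@@H]2/C=C(C)\C#C[Si](C)(C)C)cc1 | intermediate
20 | C8 TBS ether | COc1ccc(COC[C@](C)(O[Si](CC)(CC)CC)C[C@@H](O[Si](C)(C)C(C)(C)C)[C@H]2CC(=O)O[C@@H]2/C=C(C)\C#C[Si](C)(C)C)cc1 | intermediate
21 | iodoalkyne PMB ether | COc1ccc(COC[C@](C)(O[Si](CC)(CC)CC)C[C@@H](O[Si](C)(C)C(C)(C)C)[C@H]2CC(=O)O[C@@H]2/C=C(C)\C#CI)cc1 | intermediate
22 | iodoalkyne C1 primary alcohol | OC[C@](C)(O[Si](CC)(CC)CC)C[C@@H](O[Si](C)(C)C(C)(C)C)[C@H]1CC(=O)O[C@@H]1/C=C(C)\C#CI | intermediate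
23 | iodoenyne lactone aldehyde (cyclisation precursor) | O=C[C@](C)(O[Si](CC)(CC)CC)C[C@@H](O[Si](C)(C)C(C)(C)C)[C@H]1CC(=O)O[C@@H]1/C=C(C)\C#CI | intermediate
24 | alkynylchromium dichloride of 23 (solvent ligands omitted) | O=C[C@](C)(O[Si](CC)(CC)CC)C[C@@H](O[Si](C)(C)C(C)(C)C)[C@H]1CC(=O)O[C@@H]1/C=C(C)\C#C[Cr](Cl)Cl | intermediate
25 | ten-membered cyclic enyne carbinol, (1S) | C1C(=O)O[C@@H]2/C=C(C)\C#C[C@H](O)[C@](C)(O[Si](CC)(CC)CC)C[C@@H](O[Si](C)(C)C(C)(C)C)[C@@H]12 | intermediate
26 | cyclic enyne C1,C10 diol | C1C(=O)O[C@@H]2/C=C(C)\C#C[C@H](O)[C@](C)(O)C[C@@H](O[Si](C)(C)C(C)(C)C)[C@@H]12 | intermediate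
27 | C1 mesylate of 26 | C1C(=O)O[C@@H]2/C=C(C)\C#C[C@H](OS(C)(=O)=O)[C@](C)(O)C[C@@H](O[Si](C)(C)C(C)(C)C)[C@@H]12 | intermediate
28 | cyclic enyne 1,10-oxirane, (1R,10R) | C1C(=O)O[C@@H]2/C=C(C)\C#C[C@H]3O[C@]3(C)C[C@@H](O[Si](C)(C)C(C)(C)C)[C@@H]12 | intermediate
29 | (2Z,4Z)-diene 1,10-oxirane lactone, C8 OTBS | C1C(=O)O[C@@H]2/C=C(C)\C=C/[C@H]3O[C@]3(C)C[C@@H](O[Si](C)(C)C(C)(C)C)[C@@H]12 | intermediate
30 | C11 dimethylaminomethyl lactone (C11 unassigned) | CN(C)CC1C(=O)O[C@@H]2/C=C(C)\C=C/[C@H]3O[C@]3(C)C[C@@H](O[Si](C)(C)C(C)(C)C)[C@@H]12 | intermediate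
31 | trimethylammonium iodide of 30 | C[N+](C)(C)CC1C(=O)O[C@@H]2/C=C(C)\C=C/[C@H]3O[C@]3(C)C[C@@H](O[Si](C)(C)C(C)(C)C)[C@@H]12.[I-] | intermediate
32 | α-methylene lactone, C8 OTBS | C=C1C(=O)O[C@@H]2/C=C(C)\C=C/[C@H]3O[C@]3(C)C[C@@H](O[Si](C)(C)C(C)(C)C)[C@@H]12 | intermediate
33 | α-methylene lactone, C8 OH | C=C1C(=O)O[C@@H]2/C=C(C)\C=C/[C@H]3O[C@]3(C)C[C@@H](O)[C@@H]12 | intermediate
34 | tiglic acid | C/C=C(\C)C(=O)O | starting material
35 | (E)-2-methylbut-2-en-1-ol | C/C=C(\C)CO | intermediate
36 | (2R,3R)-2,3-epoxy-2-methylbutan-1-ol | OC[C@@]1(C)O[C@@H]1C | intermediate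
37 | (2S,3R)-2,3-dimethyloxirane-2-carboxylic acid | OC(=O)[C@@]1(C)O[C@@H]1C | intermediate
38 | mixed anhydride of 37 with 2,4,6-trichlorobenzoic acid | O=C(OC(=O)[C@@]1(C)O[C@@H]1C)c1c(Cl)cc(Cl)cc1Cl | intermediate
39 | CNP0122107.1, (1R,6R,7R,8R,10R) with (2S,3R) acyl group | C=C1C(=O)O[C@@H]2/C=C(C)\C=C/[C@H]3O[C@]3(C)C[C@@H](OC(=O)[C@@]3(C)O[C@@H]3C)[C@@H]12 | target

**Step count**
Total: 27 steps.
Longest linear sequence: 20 steps (1, 2, 4–6, 10–23, 27).

**Steps most likely to fail**

1. Step 18. The ten-membered closure may lose out to intermolecular coupling, or the alkynylchromium may attack the wrong face of the C1 aldehyde because ring strain overrides the Felkin–Anh preference. Fallback for poor facial selectivity: setting out from 23, the cyclisation is run without regard to C1, and the carbinol mixture containing the C1-epimeric carbinol F1 is oxidised with Dess–Martin periodinane to the ten-membered ynone F2. Reduction of F2 with (R)-2-methyl-CBS-oxazaborolidine and catecholborane, the alkynyl group acting as the small substituent, should then set C1 by reagent control and rejoin the route at 25.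

2. Step 13. Facial discrimination in the oxazaborolidine reduction may be poor, because the C9 methylene carries a quaternary carbon and can compete with C7 as the large group. Fallback: setting out from 18, reduction with NaBH4 and CeCl3·7H2O in MeOH at −78 °C would give both C8 epimers. After separation, the (8S) alcohol F3 is inverted by Mitsunobu esterification (PPh3, diisopropyl azodicarboxylate, chloroacetic acid) to the (8R) chloroacetate F4, which is cleaved with thiourea and NaHCO3 in EtOH to rejoin the route at 19.

3. Step 10. The basic, hindered sulfonyl carbanion may enolise the α-branched aldehyde, trigger β-elimination that opens the lactone, or add reversibly. Fallback: setting out from 9, LiSEt (EtSH, n-BuLi, THF, 0 °C) displaces the auxiliary to give the thioester F5. Acylation of lithiated 15 (2.2 equiv) with F5 at −78 °C would give the β-keto sulfone by acyl substitution instead of aldehyde addition and oxidation, rejoining the route at 17.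

**Further compounds**
F1 | step 18 | C1 epimer (1R) of carbinol 25 | C1C(=O)O[C@@H]2/C=C(C)\C#C[C@@H](O)[C@](C)(O[Si](CC)(CC)CC)C[C@@H](O[Si](C)(C)C(C)(C)C)[C@@H]12
F2 | step 18 | ten-membered ynone (C1 ketone) | C1C(=O)O[C@@H]2/C=C(C)\C#CC(=O)[C@](C)(O[Si](CC)(CC)CC)C[C@@H](O[Si](C)(C)C(C)(C)C)[C@@H]12
F3 | step 13 | (8S) epimer of alcohol 19 | COc1ccc(COC[C@](C)(O[Si](CC)(CC)CC)C[C@H](O)[C@H]2CC(=O)O[C@@H]2/C=C(C)\C#C[Si](C)(C)C)cc1
F4 | step 13 | (8R) chloroacetate of 19 | COc1ccc(COC[C@](C)(O[Si](CC)(CC)CC)C[C@@H](OC(=O)CCl)[C@H]2CC(=O)O[C@@H]2/C=C(C)\C#C[Si](C)(C)C)cc1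
F5 | step 10 | S-ethyl thioester of the trans-lactone C8 acid | CCSC(=O)[C@H]1CC(=O)O[C@@H]1/C=C(C)\C#C[Si](C)(C)C
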